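A small charge of free catalyst, 6.0 mM against 0.12 M of substrate, could hold 5.00% of the substrate charged if each catalyst bound one substrate, and I used that share to bracket what these flasks would give.

in all of them: substrate 0.12 M
- epsilon: reagent 0.060 M; free catalyst 6 mM; temperature −19 °C; run made earlier
- delta: reagent 0.24 M; free catalyst 6 mM; temperature −5 °C; run made earlier
- gamma: reagent 0.12 M; free catalyst 9 mM; temperature −19 °C; run made earlier
- Monday's: reagent 0.120 M; free catalyst 6.0 mM; at −25 °C until 25 min, from then on at 0 °C; time 50 min
- Friday's: reagent 0.120 M; free catalyst 6.0 mM; temperature 0 °C; time 50 min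
- Saturday's: reagent 0.120 M; free catalyst 6.0 mM; temperature −25 °C; time 50 min

- epsilon (time / min: target / %, substrate / %): 15.0: 1.3, 67.9; 50.0: 4.4, 39.1; 80.0: 8.7, 27.5; 120: 13.5, 18.2
- delta (time / min: target / %, substrate / %): 12.0: 8.0, 37.3; 25.0: 14.4, 19.3; 40.0: 23.2, 10.2; 50.0: 26.5, 5.7
- gamma (time / min: target / %, substrate / %): 30.0: 4.6, 51.8; 60.0: 10.4, 31.9; 90.0: 16.2, 21.7; 120: 20.8, 14.0

(each reading ± 0.5 percentage points)

1. the flask that comes out highest in amount of target, in percent of the substrate charged, or "all alike" when all lie within 1.5 percentage points (Monday's / Friday's / Saturday's / all alike)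
2. target at the end, in percent of the substrate charged, Monday's
3. target at the end, in percent of the substrate charged, Friday's
4. target at the end, in percent of the substrate charged, Saturday's



Two pairs of readings guided me. The epsilon run had target 13.5% at substrate 18.2% and the delta run had target 14.4% at substrate 19.3%, but higher up the epsilon run had target 4.4% at substrate 39.1% and the delta run had target 8.0% at substrate 37.3%, a gap of 3.6 percentage points against a scatter of 0.5 points. So these two runs did not share one curve of target against substrate, and I took the delta run, at −5 °C, as my guide to Friday's flask, for an estimate and not a proof. Friday's flask at 0 °C stood warmer than the delta run at −5 °C for the same 50 min, though with half the reagent, so I took the delta run's last target, 26.5%, as an estimated floor for it. That last reading also gave my estimate from above, on the guess that Friday's flask had no more target within reach than the delta run: c(target) + c(substrate) + the held share came to 37.2%. I call this the ceiling, the target read plus what could still become target. Without the held share the sum was 32.2%, the tightest I could go, and I committed to the middle of floor and that sum, 29.3%. Monday's and Saturday's flasks spent time colder than Friday's, so I expected less target in them.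

The forecast gave Friday's 34% (27% to 43%), Monday's 24% and Saturday's 2.3%, with Friday's highest, holding that “temperature simply rescales time”. Its Friday's value lay inside my bracket but above my tightened sum, and its high end stood above the ceiling.

The flasks gave 30.2% on Friday's, 22.6% on Monday's and 2.05% on Saturday's, with Friday's highest. Friday's value fell inside my bracket and inside the forecast's range.

    substrate + free catalyst ⇌ catalyst intermediate A (K = 72.4 M⁻¹, k = 0.307 M⁻¹ s⁻¹, Ea = 39.0 kJ mol⁻¹, ΔH = −29.0 kJ mol⁻¹)
    reagent + catalyst intermediate A → catalyst intermediate B (k = 0.332 M⁻¹ s⁻¹, Ea = 38.0 kJ mol⁻¹)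
    catalyst intermediate B ⇌ by-product + catalyst intermediate C (K = 0.890 M, k = 0.0410 s⁻¹, Ea = 78.0 kJ mol⁻¹, ΔH = −52.0 kJ mol⁻¹)
    catalyst intermediate C ⇌ catalyst intermediate D (K = 1.40, k = 0.00676 s⁻¹, Ea = 72.0 kJ mol⁻¹, ΔH = −85.0 kJ mol⁻¹)
    catalyst intermediate D → free catalyst + target (k = 0.131 s⁻¹, Ea = 68.0 kJ mol⁻¹)
    2 substrate → self-condensation product (k = 0.0131 M⁻¹ s⁻¹, Ea = 60.0 kJ mol⁻¹)
    substrate + by-product → side product (k = 2.84 × 10⁻⁴ M⁻¹ s⁻¹, Ea = 67.0 kJ mol⁻¹)
    (constants at 0 °C)

Left until 500 min, Friday's flask reached 31.9%, under the ceiling, beside self-condensation product 67.8%. Free catalyst at 4.64 mM, the rest held, moved Friday's target by 5 points, against 3.2 points between the result and the forecast's low end. The same reckoning on Monday's flask at 50.0 min gave floor 22.6% and ceiling 35.9%. The neighbour, Monday's flask read at 2.0 h, gave 32.0%, inside that bracket, with substrate, the limiting reagent, down to 0.016%.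

Readings and results are simulated with constants of no real substance; scatter was added.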